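The route rests on disconnecting the C5–C6 bond of the cyclohexane ring (C1 = CHOAc, C4 = C(CH3)OH, C5 = CH, C6 = CMe2; the chain C1'–C5' runs from C5 to the ether oxygen). The key step exploits that quaternary C6 sits beside the C1 oxygen and that C4, C5 and C1' trace the carbinol and vinyl carbons of (R)-linalool. The tetrasubstituted enolate of an acyclic isopropyl ketone adds to an E-vinyl sulfone, which at once closes the ring, builds the quaternary centre, sets C5 relative to C4 and leaves a sulfone on C1' for the chain. The precursor is a linalool-derived silyloxy keto vinyl sulfone.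

Key step: step 6

Remark: (R)-linalool and (S)-citramalic acid of high enantiomeric purity are assumed; the atom labels C1–C6 and C1'–C5' used below are those of the target.

Step 1
Reactants: 1 (R)-linalool
Product: 2 (3R)-3,7-dimethyl-3-(triethylsilyloxy)octa-1,6-diene
Conditions: TESOTf, 2,6-lutidine, CH2Cl2, −78 → 0 °C
Reagents that add atoms: triethylsilyl trifluoromethanesulfonate, CC[Si](CC)(CC)OS(=O)(=O)C(F)(F)F
Why: Silyl ether protection with a silyl triflate and a hindered pyridine base silylates the tertiary allylic alcohol without breaking its C–O bond, so the carbinol configuration (later C4) is retained.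

Step 2
Reactants: 2 (3R)-3,7-dimethyl-3-(triethylsilyloxy)octa-1,6-diene
Product: 3 (3R)-6,7-epoxy-3,7-dimethyl-3-(triethylsilyloxy)oct-1-ene (both epimers at the oxirane CH)
Conditions: mCPBA, NaHCO3, CH2Cl2, 0 °C
Reagents that add atoms: 3-chloroperoxybenzoic acid, OOC(=O)c1cccc(Cl)c1
Why: Prilezhaev epoxidation is much faster at the electron-rich trisubstituted alkene than at the vinyl group; the uncontrolled oxirane stereocentre is erased in step 3.

Step 3
Reactants: 3 (3R)-6,7-epoxy-3,7-dimethyl-3-(triethylsilyloxy)oct-1-ene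
Product: 4 (6R)-2,6-dimethyl-6-(triethylsilyloxy)oct-7-en-3-one
Conditions: BF3·OEt2 (0.2 equiv), CH2Cl2, −78 °C, short contact; Et3N quench
Reagents that add atoms: none
Why: Meinwald rearrangement: the Lewis acid opens the oxirane at its tertiary carbon and a 1,2-hydride shift from the neighbouring CH should give the isopropyl ketone, while low temperature and a substoichiometric Lewis acid spare the tertiary silyl ether.

Step 4
Reactants: 4 (6R)-2,6-dimethyl-6-(triethylsilyloxy)oct-7-en-3-one
Product: 6 (2R)-2,6-dimethyl-5-oxo-2-(triethylsilyloxy)heptanal, via secondary ozonide 5 (not isolated)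
Conditions: O3, CH2Cl2, −78 °C; then PPh3, −78 °C → rt
Reagents that add atoms: ozone, [O-][O+]=O
Why: Ozonolysis with reductive work-up cleaves the only remaining alkene; the aldehyde has a fully substituted α-carbon and cannot enolise, so the adjacent stereocentre is safe.

Step 5
Reactants: 6 (2R)-2,6-dimethyl-5-oxo-2-(triethylsilyloxy)heptanal; 7 diethyl (phenylsulfonyl)methylphosphonate
Product: 9 (6R,7E)-2,6-dimethyl-8-(phenylsulfonyl)-6-(triethylsilyloxy)oct-7-en-3-one, via sodium phosphonate carbanion 8 (not isolated)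
Conditions: NaH, THF, 0 °C (anion of 7, no excess base); then 6, 0 °C → rt
Reagents that add atoms: none
Why: Horner–Wadsworth–Emmons olefination: the weakly basic sulfonyl-stabilised phosphonate anion attacks only the aldehyde, not the hindered ketone, and should give the E-vinyl sulfone under the usual thermodynamic control.

Step 6
Reactants: 9 (6R,7E)-2,6-dimethyl-8-(phenylsulfonyl)-6-(triethylsilyloxy)oct-7-en-3-one
Product: 12 (3S,4R)-2,2,4-trimethyl-3-[(phenylsulfonyl)methyl]-4-(triethylsilyloxy)cyclohexan-1-one, via potassium enolate 10 (not isolated), via cyclised sulfonyl carbanion 11 (not isolated)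
Conditions: KOtBu (0.3 equiv), 18-crown-6 (0.3 equiv), THF–t-BuOH (9:1), 0.02 M, −40 → 0 °C; AcOH quench
Reagents that add atoms: none
Why: tert-Butoxide deprotonates both α-positions reversibly, but the C2 enolate could only close a cyclobutane and O-attack is reversible, so the substrate drains through tetrasubstituted enolate 10, whose C6 adds to the β-carbon C5 of the vinyl sulfone; the α-sulfonyl carbanion 11 is then protonated by tert-butanol, which regenerates the base. The closest known reaction type is the base-mediated intramolecular Michael addition of ketone enolates to vinyl sulfones. The cyclohexanone ring closes in the 6-(enolendo)-exo-trig mode, which is favoured for enolates. The new C5 stereocentre is controlled by the existing C4 centre through a chair transition state with the E-sulfonylvinyl group equatorial and the C4 oxygen axial, which places C1' cis to the C4 oxygen. This selectivity is needed because C5 cannot be epimerised later, and two features should secure it: the axial C4 substituent is syn to the C6 methyl that becomes axial, a contact far cheaper for the silyloxy oxygen (silyl group turned outwards) than for a methyl group, and the crown-ether-sequestered potassium enolate should react through an open transition state that keeps the sulfonyl group anti to the enolate oxygen (equatorial) instead of bridged to it (axial). The vinyl sulfone has no γ-hydrogen and so cannot isomerise to an allyl sulfone, and dilution suppresses intermolecular addition.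

Step 7
Reactants: 12 (3S,4R)-2,2,4-trimethyl-3-[(phenylsulfonyl)methyl]-4-(triethylsilyloxy)cyclohexan-1-one
Product: 13 (1R,3S,4R)-2,2,4-trimethyl-3-[(phenylsulfonyl)methyl]-4-(triethylsilyloxy)cyclohexan-1-ol
Conditions: LiBH(s-Bu)3, THF, −78 → −20 °C; then NaOH, H2O2, 0 °C
Reagents that add atoms: none
Why: Hindered trialkylborohydride reduction: the bulky reagent avoids the axial trajectory past the axial hydrogens at C3 and C5 and delivers hydride equatorially, which should give the axial (1R) alcohol, as in reductions of 4,4-dimethyl-3-keto steroids and triterpenoids.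

Step 8
Reactants: 14 (S)-citramalic acid
Product: 15 (2S)-2-methylbutane-1,2,4-triol
Conditions: BH3·SMe2, B(OMe)3, THF, 0 °C → rt; MeOH quench
Reagents that add atoms: none
Why: Borane reduction converts both carboxylic acids into primary alcohols and does not touch the tertiary carbinol centre.

Step 9
Reactants: 15 (2S)-2-methylbutane-1,2,4-triol
Product: 16 2-[(4S)-2,2,4-trimethyl-1,3-dioxolan-4-yl]ethan-1-ol
Conditions: 2,2-dimethoxypropane, acetone, TsOH·H2O (cat.), rt
Reagents that add atoms: 2,2-dimethoxypropane, COC(C)(C)OC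
Why: Thermodynamic acetalisation: acetone prefers the five-membered dioxolane on the 1,2-diol, because a six-membered acetonide through the tertiary oxygen would carry syn-axial methyl groups, so the C4 hydroxyl stays free.

Step 10
Reactants: 16 2-[(4S)-2,2,4-trimethyl-1,3-dioxolan-4-yl]ethan-1-ol
Product: 17 tert-butyl(diphenyl){2-[(4S)-2,2,4-trimethyl-1,3-dioxolan-4-yl]ethoxy}silane
Conditions: TBDPSCl, imidazole, DMF, rt
Reagents that add atoms: tert-butyl(chloro)diphenylsilane, CC(C)(C)[Si](Cl)(c1ccccc1)c1ccccc1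
Why: Standard silylation of the only free hydroxyl; this silyl ether tolerates the aqueous acid, alkoxide and organolithium conditions that follow.

Step 11
Reactants: 17 tert-butyl(diphenyl){2-[(4S)-2,2,4-trimethyl-1,3-dioxolan-4-yl]ethoxy}silane
Product: 18 (2S)-4-(tert-butyldiphenylsilyloxy)-2-methylbutane-1,2-diol
Conditions: AcOH–H2O (4:1), 40 °C
Reagents that add atoms: none
Why: Acid-catalysed acetal hydrolysis frees the 1,2-diol, while the tert-butyldiphenylsilyl ether is stable to aqueous acetic acid.

Step 12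
Reactants: 18 (2S)-4-(tert-butyldiphenylsilyloxy)-2-methylbutane-1,2-diol
Product: 20 tert-butyl{2-[(2S)-2-methyloxiran-2-yl]ethoxy}diphenylsilane, via primary monotosylate 19 (not isolated)
Conditions: NaH (2.2 equiv), N-tosylimidazole, THF, 0 °C → rt
Reagents that add atoms: none
Why: One-flask epoxide formation from a 1,2-diol: the primary alkoxide is sulfonylated selectively and the tertiary alkoxide displaces the tosylate (intramolecular Williamson reaction, 3-exo-tet), with retention at the quaternary centre because its C–O bond is never broken.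

Step 13
Reactants: 13 (1R,3S,4R)-2,2,4-trimethyl-3-[(phenylsulfonyl)methyl]-4-(triethylsilyloxy)cyclohexan-1-ol; 20 tert-butyl{2-[(2S)-2-methyloxiran-2-yl]ethoxy}diphenylsilane
Product: 22 (1R,3S,4R)-3-[(3S)-5-(tert-butyldiphenylsilyloxy)-3-hydroxy-3-methyl-1-(phenylsulfonyl)pentyl]-2,2,4-trimethyl-4-(triethylsilyloxy)cyclohexan-1-ol (both C1' epimers), via dilithiated sulfone 21 (not isolated)
Conditions: n-BuLi (2.1 equiv), THF, −78 → −20 °C; then 20 (1.5 equiv), DMPU, −20 °C → rt; aq NH4Cl
Reagents that add atoms: none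
Why: Alkylation of an α-sulfonyl carbanion with an epoxide: after the hydroxyl is deprotonated, the second equivalent of base gives the C1' carbanion, which attacks the unsubstituted oxirane carbon C2' (SN2), so C3' comes unchanged from citramalate (its descriptor reads S here only because of CIP priorities) and the C1' epimers are removed in step 14.

Step 14
Reactants: 22 (1R,3S,4R)-3-[(3S)-5-(tert-butyldiphenylsilyloxy)-3-hydroxy-3-methyl-1-(phenylsulfonyl)pentyl]-2,2,4-trimethyl-4-(triethylsilyloxy)cyclohexan-1-ol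
Product: 23 (1R,3S,4R)-3-[(3R)-5-(tert-butyldiphenylsilyloxy)-3-hydroxy-3-methylpentyl]-2,2,4-trimethyl-4-(triethylsilyloxy)cyclohexan-1-ol
Conditions: Na/Hg (6% sodium amalgam), Na2HPO4, THF–MeOH, −20 → 0 °C
Reagents that add atoms: none
Why: Reductive desulfonylation by electron transfer cleaves the C1'–S bond to C–H; no leaving group sits β to the sulfone, and the buffered medium leaves silyl ethers and alcohols alone.

Step 15
Reactants: 23 (1R,3S,4R)-3-[(3R)-5-(tert-butyldiphenylsilyloxy)-3-hydroxy-3-methylpentyl]-2,2,4-trimethyl-4-(triethylsilyloxy)cyclohexan-1-ol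
Product: 24 (1R,3S,4R)-3-[(3R)-5-(tert-butyldiphenylsilyloxy)-3-hydroxy-3-methylpentyl]-2,2,4-trimethyl-4-(triethylsilyloxy)cyclohexyl acetate
Conditions: Ac2O, pyridine, DMAP (cat.), CH2Cl2, rt
Reagents that add atoms: acetic anhydride, CC(=O)OC(C)=O
Why: DMAP-catalysed acylation should esterify the only secondary hydroxyl with retention at C1; the tertiary C3' hydroxyl and the silyl ethers should not react under these conditions.

Step 16
Reactants: 24 (1R,3S,4R)-3-[(3R)-5-(tert-butyldiphenylsilyloxy)-3-hydroxy-3-methylpentyl]-2,2,4-trimethyl-4-(triethylsilyloxy)cyclohexyl acetate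
Product: 25 (1R,3S,4R)-3-[(3R)-3,5-dihydroxy-3-methylpentyl]-4-hydroxy-2,2,4-trimethylcyclohexyl acetate
Conditions: HF·pyridine, THF–pyridine, 0 °C → rt
Reagents that add atoms: none
Why: Fluoride-induced desilylation removes both silyl ethers in one operation under buffered conditions in which the acetate and the tertiary alcohols are stable.

Step 17
Reactants: 25 (1R,3S,4R)-3-[(3R)-3,5-dihydroxy-3-methylpentyl]-4-hydroxy-2,2,4-trimethylcyclohexyl acetate; 26 umbelliferone
Product: 27 (1R,3S,4R)-4-hydroxy-3-{(3R)-3-hydroxy-3-methyl-5-[(2-oxo-2H-chromen-7-yl)oxy]pentyl}-2,2,4-trimethylcyclohexyl acetate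
Conditions: PPh3, DIAD, THF, 0 °C → rt
Reagents that add atoms: none
Why: Mitsunobu etherification: the acidic 7-hydroxyl of umbelliferone displaces the activated primary C5' oxygen, while the two tertiary alcohols cannot be activated and the acetate is untouched.

Compound list
1 | (R)-linalool, (3R)-3,7-dimethylocta-1,6-dien-3-ol | CC(C)=CCC[C@@](C)(O)C=C | starting material
2 | (3R)-3,7-dimethyl-3-(triethylsilyloxy)octa-1,6-diene | CC(C)=CCC[C@@](C)(O[Si](CC)(CC)CC)C=C | intermediate
3 | (3R)-6,7-epoxy-3,7-dimethyl-3-(triethylsilyloxy)oct-1-ene, both epimers at the oxirane CH | CC1(C)OC1CC[C@@](C)(O[Si](CC)(CC)CC)C=C | intermediate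
4 | (6R)-2,6-dimethyl-6-(triethylsilyloxy)oct-7-en-3-one | CC(C)C(=O)CC[C@@](C)(O[Si](CC)(CC)CC)C=C | intermediate
5 | secondary ozonide of 4, (6R)-2-methyl-6-(1,2,4-trioxolan-3-yl)-6-(triethylsilyloxy)heptan-3-one, not isolated | CC(C)C(=O)CC[C@@](C)(O[Si](CC)(CC)CC)C1OCOO1 | intermediate
6 | (2R)-2,6-dimethyl-5-oxo-2-(triethylsilyloxy)heptanal | CC(C)C(=O)CC[C@@](C)(O[Si](CC)(CC)CC)C=O | intermediate
7 | diethyl (phenylsulfonyl)methylphosphonate | CCOP(=O)(CS(=O)(=O)c1ccccc1)OCC | starting material
8 | sodium salt of the carbanion of 7, not isolated | CCOP(=O)([CH-]S(=O)(=O)c1ccccc1)OCC.[Na+] | intermediate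
9 | (6R,7E)-2,6-dimethyl-8-(phenylsulfonyl)-6-(triethylsilyloxy)oct-7-en-3-one | CC(C)C(=O)CC[C@@](C)(O[Si](CC)(CC)CC)/C=C/S(=O)(=O)c1ccccc1 | intermediate
10 | potassium (6R,7E)-2,6-dimethyl-8-(phenylsulfonyl)-6-(triethylsilyloxy)octa-2,7-dien-3-olate, tetrasubstituted enolate, not isolated | CC(C)=C([O-])CC[C@@](C)(O[Si](CC)(CC)CC)/C=C/S(=O)(=O)c1ccccc1.[K+] | intermediate
11 | potassium α-sulfonyl carbanion of 12, not isolated | O=C1CC[C@@](C)(O[Si](CC)(CC)CC)[C@@H]([CH-]S(=O)(=O)c2ccccc2)C1(C)C.[K+] | intermediate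
12 | (3S,4R)-2,2,4-trimethyl-3-[(phenylsulfonyl)methyl]-4-(triethylsilyloxy)cyclohexan-1-one, sulfonylmethyl cis to the silyloxy group | O=C1CC[C@@](C)(O[Si](CC)(CC)CC)[C@@H](CS(=O)(=O)c2ccccc2)C1(C)C | intermediate
13 | (1R,3S,4R)-2,2,4-trimethyl-3-[(phenylsulfonyl)methyl]-4-(triethylsilyloxy)cyclohexan-1-ol, axial hydroxyl | O[C@@H]1CC[C@@](C)(O[Si](CC)(CC)CC)[C@@H](CS(=O)(=O)c2ccccc2)C1(C)C | intermediate
14 | (S)-citramalic acid, (2S)-2-hydroxy-2-methylbutanedioic acid | C[C@](O)(CC(=O)O)C(=O)O | starting material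
15 | (2S)-2-methylbutane-1,2,4-triol | C[C@](O)(CCO)CO | intermediate
16 | 2-[(4S)-2,2,4-trimethyl-1,3-dioxolan-4-yl]ethan-1-ol | C[C@]1(CCO)COC(C)(C)O1 | intermediate
17 | tert-butyl(diphenyl){2-[(4S)-2,2,4-trimethyl-1,3-dioxolan-4-yl]ethoxy}silane | C[C@]1(CCO[Si](c2ccccc2)(c2ccccc2)C(C)(C)C)COC(C)(C)O1 | intermediate
18 | (2S)-4-(tert-butyldiphenylsilyloxy)-2-methylbutane-1,2-diol | C[C@](O)(CCO[Si](c1ccccc1)(c1ccccc1)C(C)(C)C)CO | intermediate
19 | primary monotosylate of 18 as its sodium tertiary alkoxide, (2S) configuration, not isolated | C[C@]([O-])(CCO[Si](c1ccccc1)(c1ccccc1)C(C)(C)C)COS(=O)(=O)c1ccc(C)cc1.[Na+] | intermediate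
20 | tert-butyl{2-[(2S)-2-methyloxiran-2-yl]ethoxy}diphenylsilane | C[C@]1(CCO[Si](c2ccccc2)(c2ccccc2)C(C)(C)C)CO1 | intermediate
21 | dilithio derivative of 13 (C1 alkoxide and C1' carbanion), not isolated | [Li+].[Li+].[O-][C@@H]1CC[C@@](C)(O[Si](CC)(CC)CC)[C@@H]([CH-]S(=O)(=O)c2ccccc2)C1(C)C | intermediate
22 | (1R,3S,4R)-3-[(3S)-5-(tert-butyldiphenylsilyloxy)-3-hydroxy-3-methyl-1-(phenylsulfonyl)pentyl]-2,2,4-trimethyl-4-(triethylsilyloxy)cyclohexan-1-ol, both epimers at the sulfonyl-bearing carbon | O[C@@H]1CC[C@@](C)(O[Si](CC)(CC)CC)[C@@H](C(C[C@@](C)(O)CCO[Si](c2ccccc2)(c2ccccc2)C(C)(C)C)S(=O)(=O)c2ccccc2)C1(C)C | intermediate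
23 | (1R,3S,4R)-3-[(3R)-5-(tert-butyldiphenylsilyloxy)-3-hydroxy-3-methylpentyl]-2,2,4-trimethyl-4-(triethylsilyloxy)cyclohexan-1-ol | O[C@@H]1CC[C@@](C)(O[Si](CC)(CC)CC)[C@@H](CC[C@@](C)(O)CCO[Si](c2ccccc2)(c2ccccc2)C(C)(C)C)C1(C)C | intermediate
24 | (1R,3S,4R)-3-[(3R)-5-(tert-butyldiphenylsilyloxy)-3-hydroxy-3-methylpentyl]-2,2,4-trimethyl-4-(triethylsilyloxy)cyclohexyl acetate | CC(=O)O[C@@H]1CC[C@@](C)(O[Si](CC)(CC)CC)[C@@H](CC[C@@](C)(O)CCO[Si](c2ccccc2)(c2ccccc2)C(C)(C)C)C1(C)C | intermediate
25 | (1R,3S,4R)-3-[(3R)-3,5-dihydroxy-3-methylpentyl]-4-hydroxy-2,2,4-trimethylcyclohexyl acetate | CC(=O)O[C@@H]1CC[C@@](C)(O)[C@@H](CC[C@@](C)(O)CCO)C1(C)C | intermediate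
26 | umbelliferone, 7-hydroxy-2H-chromen-2-one | O=c1ccc2ccc(O)cc2o1 | starting material
27 | (1R,3S,4R)-4-hydroxy-3-{(3R)-3-hydroxy-3-methyl-5-[(2-oxo-2H-chromen-7-yl)oxy]pentyl}-2,2,4-trimethylcyclohexyl acetate (CNP0333962.1) | CC(=O)O[C@@H]1CC[C@@](C)(O)[C@@H](CC[C@@](C)(O)CCOc2ccc3ccc(=O)oc3c2)C1(C)C | target

Total step count: 17 (steps 1–7 and 13–17 on the main line, steps 8–12 for the epoxide).
Longest linear sequence: 12 steps, from (R)-linalool through steps 1–7 and 13–17.

Steps most likely to fail

1. Step 6 (key step). The closure may run through the competing chair in which the sulfonylvinyl group is axial (a cation-bridged arrangement) or the C4 methyl is axial. That would mean poor facial selectivity at C5, and the C5 epimer cannot be corrected afterwards. The fallback sets out from 6 and returns at 12. It ties the C4 oxygen to C1', so that ring fusion fixes C5 instead of a conformational preference. Desilylation of 6 (HF·pyridine, THF) gives (2R)-2-hydroxy-2,6-dimethyl-5-oxoheptanal F1. Knoevenagel condensation with methyl (phenylsulfonyl)acetate (piperidine, AcOH, toluene, reflux) and lactonisation of the tertiary hydroxyl give the sulfonyl butenolide (5R)-5-methyl-5-(4-methyl-3-oxopentyl)-3-(phenylsulfonyl)furan-2(5H)-one F2. KOtBu (1.1 equiv, THF, −20 °C) then forms the same C5–C6 bond by intramolecular Michael addition of the same enolate carbon to the butenolide β-carbon. The tether attached at C4 can reach only the face on which it sits, so only the cis-fused lactone (3aS,7aR)-4,4,7a-trimethyl-3-(phenylsulfonyl)hexahydro-1-benzofuran-2,5-dione F3 can form, with the C4 oxygen and C1' cis. Saponification (LiOH, THF–H2O) and thermal decarboxylation of the α-sulfonyl carboxylate (wet DMSO, 120 °C) give (3S,4R)-4-hydroxy-2,2,4-trimethyl-3-[(phenylsulfonyl)methyl]cyclohexan-1-one F4. TESOTf and 2,6-lutidine then return 12.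

2. Step 13. The substitution may be too slow: the carbanion carbon hangs on a CH between two quaternary carbons, the electrophilic CH2 is next to a fully substituted carbon, and the dianion aggregates, so the epoxide may decompose on prolonged warming. The fallback sets out from 13 and returns at 22. It uses a Lewis-acid-assisted opening by a monoanion. The C1 hydroxyl is capped (TMSCl, imidazole, CH2Cl2) to give trimethyl{[(1R,3S,4R)-2,2,4-trimethyl-3-[(phenylsulfonyl)methyl]-4-(triethylsilyloxy)cyclohexyl]oxy}silane F5. One equivalent of n-BuLi (THF, −78 °C), then BF3·OEt2 and 20 at −78 °C, give the C1-trimethylsilyl ether of the adduct, F6. K2CO3 in MeOH cleaves only this secondary trimethylsilyl ether and delivers 22.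

3. Step 3. The silyl ether oxygen may capture the developing tertiary cation (cyclic ether formation with loss of the silyl group), or an alkyl group may migrate instead of hydride. The fallback sets out from 3 and returns at 4. It replaces the rearrangement by cleavage and re-addition. H5IO6 (THF–Et2O, 0 °C) cleaves the oxirane of 3 to (4R)-4-methyl-4-(triethylsilyloxy)hex-5-enal F7 and acetone. Addition of i-PrMgBr (THF, −78 °C) gives (6R)-2,6-dimethyl-6-(triethylsilyloxy)oct-7-en-3-ol F8 as both carbinol epimers. Dess–Martin periodinane (CH2Cl2, NaHCO3) oxidises it to 4.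

Further compounds
F1 | step 6 | (2R)-2-hydroxy-2,6-dimethyl-5-oxoheptanal | CC(C)C(=O)CC[C@@](C)(O)C=O
F2 | step 6 | (5R)-5-methyl-5-(4-methyl-3-oxopentyl)-3-(phenylsulfonyl)furan-2(5H)-one | CC(C)C(=O)CC[C@@]1(C)OC(=O)C(S(=O)(=O)c2ccccc2)=C1
F3 | step 6 | (3aS,7aR)-4,4,7a-trimethyl-3-(phenylsulfonyl)hexahydro-1-benzofuran-2,5-dione, cis-fused, both C3 epimers | O=C1CC[C@@]2(C)OC(=O)C(S(=O)(=O)c3ccccc3)[C@H]2C1(C)C
F4 | step 6 | (3S,4R)-4-hydroxy-2,2,4-trimethyl-3-[(phenylsulfonyl)methyl]cyclohexan-1-one | O=C1CC[C@@](C)(O)[C@@H](CS(=O)(=O)c2ccccc2)C1(C)C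
F5 | step 13 | trimethyl{[(1R,3S,4R)-2,2,4-trimethyl-3-[(phenylsulfonyl)methyl]-4-(triethylsilyloxy)cyclohexyl]oxy}silane | C[Si](C)(C)O[C@@H]1CC[C@@](C)(O[Si](CC)(CC)CC)[C@@H](CS(=O)(=O)c2ccccc2)C1(C)C
F6 | step 13 | C1-trimethylsilyl ether of 22, both epimers at the sulfonyl-bearing carbon | C[Si](C)(C)O[C@@H]1CC[C@@](C)(O[Si](CC)(CC)CC)[C@@H](C(C[C@@](C)(O)CCO[Si](c2ccccc2)(c2ccccc2)C(C)(C)C)S(=O)(=O)c2ccccc2)C1(C)C
F7 | step 3 | (4R)-4-methyl-4-(triethylsilyloxy)hex-5-enal | O=CCC[C@@](C)(O[Si](CC)(CC)CC)C=C
F8 | step 3 | (6R)-2,6-dimethyl-6-(triethylsilyloxy)oct-7-en-3-ol, both C3 epimers | CC(C)C(O)CC[C@@](C)(O[Si](CC)(CC)CC)C=C
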